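**Assumptions.** 3-(4-Hydroxy-3,5-dimethoxyphenyl)propan-1-ol (7) is taken as a purchasable lignin-derived phenol. TBS = tert-butyldimethylsilyl and TBSO = its ether. Locants: ring A = guaiacyl ring, ring B = syringyl-type ring, C7–C8–C9 = the chain between them.

## Structural features

- The target is an 8-O-4′ neolignan. Ring A (C3–OMe, C4–O) and ring B (two OMe groups flanking the ether oxygen, a 3-hydroxypropyl chain para to it) are joined through the chain C7–C8–C9. C7 is the benzylic carbinol on ring A, C8 carries the ring B aryloxy group and C9 is a CH2OH arm.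
- The C4 oxygen of ring A is etherified with C2 of a second, achiral glycerol unit.
- The only stereocentres are the adjacent C7 (R) and C8 (S). They are erythro: 7-OH and 8-OAr are anti when Ar–C7–C8–C9 is drawn zigzag.
- Fragile points: the benzylic C7–OH para to an alkoxy group ionises in acid, which scrambles C7. Whenever C7 or C9 is at the carbonyl level, C8–H becomes acidic and β-elimination or retro-aldol cleavage is possible. Five hydroxyl groups of three kinds must be kept apart.
- The real difficulty is the anti C7/C8 diad in absolute form, at a carbon (C8) whose oxygen belongs to a di-ortho-substituted phenol. That phenol is a poor SN2 nucleophile at C8, and the auxiliary-controlled glycolate aldol that forms C7–C8 gives the syn array by its geometry.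
- The key step exploits the fact that C7 is both benzylic and oxygen-bearing, while C8 bears a heteroatom substituent and a one-carbon arm. This is the pattern G–CH(OH)–CH(X)–C=C written by a [2,3]-Wittig shift of a benzyl allyl ether, with ring A as the anion-stabilising group G, the ring B aryloxy group as X, and C9 masked as an alkene carbon.

## Logic of the disconnections

**17 ⇒ 16.** The three primary O–Si bonds are cut last. The three hydroxyls that take no part in bond construction (two on the ring A glycerol unit, one on the ring B chain) travel as one kind of silyl ether and are released together. Gain: no hydroxyl differentiation problem anywhere. Demand: a deprotection that is not acidic, because of the benzylic C7–OH.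

**16 ⇒ 14 (through 15).** The C9–O and C9–H bonds are traced back to a C=C bond: C9 is the inner carbon of an (E)-propenyl group on C8. This group is exactly what the key step leaves behind, and its outer two carbons are disposable. Gain: C9 needs no protecting group before this point. Demand: alkene cleavage that spares two electron-rich rings, and reduction of 15 before its C8–H can epimerise.

**14 ⇒ 12 (through 13): key disconnection.** The C7–C8 bond is cut and the C7 oxygen is reconnected to the carbinol carbon at the far end of the allyl array. In one sentence: the C7–C8 bond and both stereocentres arise together when the benzylic carbanion 13 of ether 12 undergoes a [2,3]-sigmatropic shift.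
- Reason: the hindered aryl ether at C8 is then made on an sp2 carbon, where no stereochemistry is at stake, and the anti diad follows from the transition-state geometry.
- Gain: one C–C bond and two adjacent stereocentres are traded for two simple C–O bonds and one isolated methyl carbinol centre.
- Demand: E enol-ether geometry and R configuration in 12, an exo-aryl envelope transition state, and [2,3]- over [1,2]-shift.

**12 ⇒ 6 + 11.** The benzylic C–O bond is cut. It is an ether to an activated benzylic carbon, made by alkoxide displacement without touching the stereocentre. Gain: two fragments of similar size, each carrying one aromatic ring. Demand: basic, non-acidic conditions, because 11 is an acid-labile γ-aryloxy allylic alcohol.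

**11 ⇒ 10 ⇒ 9 ⇒ 7 + 8.** Cut in turn: the carbinol C–H bond (enantioselective ketone reduction), one O–Si bond, and the vinyl C–O bond (conjugate addition of the phenolic oxygen of 7 to 8). Gain: the only stereocentre that must be bought is a methyl carbinol next to a conjugated ketone, and the E geometry is thermodynamic. Demand: the phenol of 7 must react in preference to its primary alcohol.

**6 ⇒ 5 ⇒ 4 ⇒ 2 + 3, and 2 ⇒ 1.** Cut in turn: the benzylic C–Cl bond, the benzylic C–H bond, the aryl O–C(sp3) bond to the glycerol C2, and two O–Si bonds. Gain: ring A and its achiral glycerol ether come from three bulk chemicals. Demand: selective silylation of the two primary hydroxyls of 1, and ether formation at a secondary carbon with an acidic phenol.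

## Other disconnections considered

**Alternative 1: C7–C8 by glycolate aldol (the first that comes to mind).**
- Cut: C7–C8, between aldehyde 4 and the boron enolate of an N-(aryloxyacetyl)oxazolidinone A1 that carries ring B.
- Forward key step: auxiliary-controlled aldol addition giving adduct A2.
- Ground for rejection: a Z-boron enolate in a closed chair transition state gives the 7,8-syn array by geometry. A2 is therefore expected to be the threo isomer, the C7 epimer of what is needed. Correction needs an inversion at a benzylic carbinol para to an alkoxy group, which ionises easily. Anti-selective glycolate variants rest on open transition states whose outcome with a bulky, chelating 2,6-dimethoxyphenoxy group cannot be argued with confidence. A stoichiometric auxiliary must be attached and cleaved; about four more operations than the chosen plan.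

**Alternative 2: C8–O bond by displacement with inversion.**
- Cut: the C8–O aryl ether bond.
- Forward key step: asymmetric dihydroxylation of cinnamate A3 to threo diol A4, selective α-sulfonylation to A5, then SN2 at C8 by the ring B phenoxide.
- Ground for rejection: the phenoxide is flanked by two methoxy groups and must attack a secondary carbon next to a free benzylic alkoxide. Intramolecular closure of that alkoxide onto C8 to the glycidate is expected to be faster. The glycidate would then open at the benzylic C7, where the electron-rich ring stabilises positive charge, placing the aryloxy group on the wrong carbon. The basic medium also threatens C8 of an α-aryloxy ester.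

**Alternative 3: stereoconvergent reduction.**
- Cut: C7–H, with C8 equilibrating.
- Forward key step: dynamic kinetic transfer hydrogenation of racemic α-aryloxy-β-keto ester A6 with RuCl(p-cymene)(TsDPEN) in HCO2H/Et3N.
- Ground for rejection: the catalyst fixes C7, but the C8 enantiomer that reacts faster is decided by which α-substituent stands anti to the incoming hydride. With an ester competing against the aryloxy group, the reduction is expected to converge on the syn hydroxy ester A7 (threo). That again forces a C7 inversion at an ionisable benzylic centre. A6 also needs its own C–C and C–O bond constructions, so the plan is longer and ends on the wrong diastereomer.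

Key step: step 9

## Route

Step 1
Reactants: 1 glycerol (propane-1,2,3-triol)
Product: 2 1,3-bis(TBSO)propan-2-ol
Conditions: TBSCl (2.05 equiv), imidazole, CH2Cl2, 0 °C to rt
Reagents that add atoms: tert-butyldimethylsilyl chloride, CC(C)(C)[Si](C)(C)Cl
Why: Steric discrimination in O-silylation: the two primary hydroxyls react well before the flanked secondary one, which is left free for the ether bond of step 2.

Step 2
Reactants: 2 1,3-bis(TBSO)propan-2-ol; 3 vanillin (4-hydroxy-3-methoxybenzaldehyde)
Product: 4 4-{[1,3-bis(TBSO)propan-2-yl]oxy}-3-methoxybenzaldehyde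
Conditions: PPh3, DIAD, THF, 0 °C to rt
Reagents that add atoms: none
Why: Mitsunobu etherification: the para-formyl phenol is acidic enough to protonate the betaine and displaces the oxyphosphonium of the secondary alcohol; the carbinol carbon is not stereogenic, so the inversion has no consequence.

Step 3
Reactants: 4 4-{[1,3-bis(TBSO)propan-2-yl]oxy}-3-methoxybenzaldehyde
Product: 5 (4-{[1,3-bis(TBSO)propan-2-yl]oxy}-3-methoxyphenyl)methanol
Conditions: NaBH4, MeOH/THF, 0 °C
Reagents that add atoms: none
Why: Chemoselective hydride reduction of the aryl aldehyde; silyl and aryl ethers are inert.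

Step 4
Reactants: 5 (4-{[1,3-bis(TBSO)propan-2-yl]oxy}-3-methoxyphenyl)methanol
Product: 6 4-{[1,3-bis(TBSO)propan-2-yl]oxy}-3-methoxybenzyl chloride
Conditions: MsCl, Et3N, CH2Cl2, 0 °C to rt; used crude
Reagents that add atoms: methanesulfonyl chloride, CS(=O)(=O)Cl
Why: The mesylate of a 4-alkoxybenzyl alcohol is displaced in the flask by the chloride released from MsCl, giving the benzyl chloride under non-acidic conditions that spare the silyl ethers.

Step 5
Reactants: 7 3-(4-hydroxy-3,5-dimethoxyphenyl)propan-1-ol; 8 but-3-yn-2-one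
Product: 9 (E)-4-[4-(3-hydroxypropyl)-2,6-dimethoxyphenoxy]but-3-en-2-one
Conditions: DABCO (10 mol%), CH2Cl2, 0 °C to rt
Reagents that add atoms: none
Why: Amine-catalysed oxa-Michael addition: the DABCO–ynone zwitterion deprotonates only the phenol (far more acidic than the primary alcohol), and addition–elimination gives the thermodynamically favoured (E)-β-aryloxy enone; no stereocentre is formed.

Step 6
Reactants: 9 (E)-4-[4-(3-hydroxypropyl)-2,6-dimethoxyphenoxy]but-3-en-2-one
Product: 10 (E)-4-{4-[3-(TBSO)propyl]-2,6-dimethoxyphenoxy}but-3-en-2-one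
Conditions: TBSCl, imidazole, DMF, rt
Reagents that add atoms: tert-butyldimethylsilyl chloride, CC(C)(C)[Si](C)(C)Cl
Why: Standard silylation of the one remaining hydroxyl; placing it after step 5 avoids any competition from the phenol.

Step 7
Reactants: 10 (E)-4-{4-[3-(TBSO)propyl]-2,6-dimethoxyphenoxy}but-3-en-2-one
Product: 11 (2R,3E)-4-{4-[3-(TBSO)propyl]-2,6-dimethoxyphenoxy}but-3-en-2-ol
Conditions: (S)-2-methyl-CBS-oxazaborolidine (20 mol%), catecholborane, toluene, −78 to −40 °C; MeOH, then aq. NaOH work-up
Reagents that add atoms: none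
Why: CBS reduction: the ketone oxygen binds the catalyst boron with the alkenyl group as the large and methyl as the small substituent, and hydride is delivered within the complex to give the (R)-carbinol, as for other (E)-alkenyl methyl ketones with the (S)-catalyst; catecholborane at low temperature avoids conjugate reduction and hydroboration, and the basic work-up protects the acid-labile γ-aryloxy allylic alcohol.

Step 8
Reactants: 11 (2R,3E)-4-{4-[3-(TBSO)propyl]-2,6-dimethoxyphenoxy}but-3-en-2-ol; 6 4-{[1,3-bis(TBSO)propan-2-yl]oxy}-3-methoxybenzyl chloride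
Product: 12 (1E,3R)-3-[(4-{[1,3-bis(TBSO)propan-2-yl]oxy}-3-methoxybenzyl)oxy]-1-{4-[3-(TBSO)propyl]-2,6-dimethoxyphenoxy}but-1-ene
Conditions: NaH, THF/DMF, 0 °C; then 6, n-Bu4NI (cat.), 0 °C to rt
Reagents that add atoms: none
Why: Williamson ether synthesis: the sodium alkoxide of 11 displaces halide from the activated benzylic carbon of 6 with iodide catalysis; the carbinol stereocentre is not involved and the enol ether is stable to base.

Step 9
Reactants: 12 (1E,3R)-3-[(4-{[1,3-bis(TBSO)propan-2-yl]oxy}-3-methoxybenzyl)oxy]-1-{4-[3-(TBSO)propyl]-2,6-dimethoxyphenoxy}but-1-ene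
Product: 14 (1R,2S,3E)-1-(4-{[1,3-bis(TBSO)propan-2-yl]oxy}-3-methoxyphenyl)-2-{4-[3-(TBSO)propyl]-2,6-dimethoxyphenoxy}pent-3-en-1-ol, via lithiated benzylic ether 13 (not isolated)
Conditions: n-BuLi (1.5 equiv), THF, −78 to −50 °C; then aq. NH4Cl
Reagents that add atoms: none
Why: Proposed new method: a [2,3]-Wittig rearrangement whose allyl terminus is the oxygen-bearing carbon of an aryl enol ether goes beyond the established scope, and the closest known reaction type is the [2,3]-Wittig shift of benzyl ethers of secondary (E)-allylic alcohols with 1,3-chirality transfer. n-BuLi removes a benzylic proton of 12 (the only C–H both α to oxygen and conjugated to an arene) to give 13, whose carbanion carbon (future C7) bonds suprafacially to the enol-ether carbon carrying the aryloxy group (future C8) while the ether O–C bond at the methyl carbinol breaks; this six-electron, five-centre shift should be feasible because the π* coefficient of an enol ether is largest at its oxygen-bearing carbon. No ring is closed; the five-membered envelope exists only in the transition state. C8 is controlled by the (R)-carbinol centre: its methyl group sits pseudo-equatorial, which gives the (E)-propenyl group and confines the breaking C–O bond, and with it the incoming carbanion, to one face of the alkene, so that C8 becomes S. C7 is controlled by the preference of the ring A aryl group for the exo position of the envelope, away from the C–H of the central allyl carbon; for an E-alkene this gives the 7,8-anti (erythro) relationship and hence 7R. The step needs [2,3]- over [1,2]-shift, secured by staying at or below −50 °C where radical dissociation–recombination is slow, and benzylic over ortho or allylic lithiation, secured by the higher kinetic acidity of the benzylic ether C–H. The lithium alkoxide formed carries only a poor leaving group (aryloxide) at the β-carbon, so the new β-aryl ether should survive until the quench.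

Step 10
Reactants: 14 (1R,2S,3E)-1-(4-{[1,3-bis(TBSO)propan-2-yl]oxy}-3-methoxyphenyl)-2-{4-[3-(TBSO)propyl]-2,6-dimethoxyphenoxy}pent-3-en-1-ol
Product: 16 (1R,2S)-1-(4-{[1,3-bis(TBSO)propan-2-yl]oxy}-3-methoxyphenyl)-2-{4-[3-(TBSO)propyl]-2,6-dimethoxyphenoxy}propane-1,3-diol, via α-aryloxy-β-hydroxy aldehyde 15 (not isolated)
Conditions: K2OsO4·2H2O (2 mol%), NaIO4, 2,6-lutidine, dioxane/H2O, rt; extractive work-up, crude 15 directly into NaBH4, MeOH, 0 °C
Reagents that add atoms: sodium periodate, [Na+].[O-]I(=O)(=O)=O (terminal oxidant; supplies the C9 oxygen through the osmium catalyst)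
Why: Lemieux–Johnson cleavage: OsO4 generated from K2OsO4 dihydroxylates the only alkene, NaIO4 cleaves the glycol and 2,6-lutidine buffers the medium; 15 is reduced at once with NaBH4 so that the C8–H next to the aldehyde has no time to epimerise, and C7 is not touched.

Step 11
Reactants: 16 (1R,2S)-1-(4-{[1,3-bis(TBSO)propan-2-yl]oxy}-3-methoxyphenyl)-2-{4-[3-(TBSO)propyl]-2,6-dimethoxyphenoxy}propane-1,3-diol
Product: 17 (1R,2S)-1-{4-[(1,3-dihydroxypropan-2-yl)oxy]-3-methoxyphenyl}-2-[4-(3-hydroxypropyl)-2,6-dimethoxyphenoxy]propane-1,3-diol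
Conditions: n-Bu4NF, THF, 0 °C to rt
Reagents that add atoms: none
Why: Fluoride cleaves all three primary silyl ethers under non-acidic conditions, so the benzylic C7–OH cannot ionise and neither stereocentre is touched.

## Compound list

1 | glycerol (propane-1,2,3-triol) | OCC(O)CO | starting material
2 | 1,3-bis[(tert-butyldimethylsilyl)oxy]propan-2-ol | CC(C)(C)[Si](C)(C)OCC(O)CO[Si](C)(C)C(C)(C)C | intermediate
3 | vanillin (4-hydroxy-3-methoxybenzaldehyde) | COc1cc(C=O)ccc1O | starting material
4 | 4-{[1,3-bis(TBSO)propan-2-yl]oxy}-3-methoxybenzaldehyde | COc1cc(C=O)ccc1OC(CO[Si](C)(C)C(C)(C)C)CO[Si](C)(C)C(C)(C)C | intermediate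
5 | (4-{[1,3-bis(TBSO)propan-2-yl]oxy}-3-methoxyphenyl)methanol | COc1cc(CO)ccc1OC(CO[Si](C)(C)C(C)(C)C)CO[Si](C)(C)C(C)(C)C | intermediate
6 | 4-{[1,3-bis(TBSO)propan-2-yl]oxy}-3-methoxybenzyl chloride | COc1cc(CCl)ccc1OC(CO[Si](C)(C)C(C)(C)C)CO[Si](C)(C)C(C)(C)C | intermediate
7 | 3-(4-hydroxy-3,5-dimethoxyphenyl)propan-1-ol (dihydrosinapyl alcohol) | COc1cc(CCCO)cc(OC)c1O | starting material
8 | but-3-yn-2-one | CC(=O)C#C | starting material
9 | (E)-4-[4-(3-hydroxypropyl)-2,6-dimethoxyphenoxy]but-3-en-2-one | CC(=O)/C=C/Oc1c(OC)cc(CCCO)cc1OC | intermediate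
10 | (E)-4-{4-[3-(TBSO)propyl]-2,6-dimethoxyphenoxy}but-3-en-2-one | CC(=O)/C=C/Oc1c(OC)cc(CCCO[Si](C)(C)C(C)(C)C)cc1OC | intermediate
11 | (2R,3E)-4-{4-[3-(TBSO)propyl]-2,6-dimethoxyphenoxy}but-3-en-2-ol | C[C@@H](O)/C=C/Oc1c(OC)cc(CCCO[Si](C)(C)C(C)(C)C)cc1OC | intermediate
12 | (1E,3R)-3-[(4-{[1,3-bis(TBSO)propan-2-yl]oxy}-3-methoxybenzyl)oxy]-1-{4-[3-(TBSO)propyl]-2,6-dimethoxyphenoxy}but-1-ene | C[C@@H](OCc1ccc(OC(CO[Si](C)(C)C(C)(C)C)CO[Si](C)(C)C(C)(C)C)c(OC)c1)/C=C/Oc1c(OC)cc(CCCO[Si](C)(C)C(C)(C)C)cc1OC | intermediate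
13 | benzylic α-lithio derivative of 12 (carbanion centre configurationally labile) | C[C@@H](OC([Li])c1ccc(OC(CO[Si](C)(C)C(C)(C)C)CO[Si](C)(C)C(C)(C)C)c(OC)c1)/C=C/Oc1c(OC)cc(CCCO[Si](C)(C)C(C)(C)C)cc1OC | intermediate
14 | (1R,2S,3E)-1-(4-{[1,3-bis(TBSO)propan-2-yl]oxy}-3-methoxyphenyl)-2-{4-[3-(TBSO)propyl]-2,6-dimethoxyphenoxy}pent-3-en-1-ol | COc1cc([C@@H](O)[C@H](/C=C/C)Oc2c(OC)cc(CCCO[Si](C)(C)C(C)(C)C)cc2OC)ccc1OC(CO[Si](C)(C)C(C)(C)C)CO[Si](C)(C)C(C)(C)C | intermediate
15 | (2R,3R)-3-(4-{[1,3-bis(TBSO)propan-2-yl]oxy}-3-methoxyphenyl)-3-hydroxy-2-{4-[3-(TBSO)propyl]-2,6-dimethoxyphenoxy}propanal | COc1cc([C@@H](O)[C@H](C=O)Oc2c(OC)cc(CCCO[Si](C)(C)C(C)(C)C)cc2OC)ccc1OC(CO[Si](C)(C)C(C)(C)C)CO[Si](C)(C)C(C)(C)C | intermediate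
16 | (1R,2S)-1-(4-{[1,3-bis(TBSO)propan-2-yl]oxy}-3-methoxyphenyl)-2-{4-[3-(TBSO)propyl]-2,6-dimethoxyphenoxy}propane-1,3-diol | COc1cc([C@@H](O)[C@H](CO)Oc2c(OC)cc(CCCO[Si](C)(C)C(C)(C)C)cc2OC)ccc1OC(CO[Si](C)(C)C(C)(C)C)CO[Si](C)(C)C(C)(C)C | intermediate
17 | (1R,2S)-1-{4-[(1,3-dihydroxypropan-2-yl)oxy]-3-methoxyphenyl}-2-[4-(3-hydroxypropyl)-2,6-dimethoxyphenoxy]propane-1,3-diol | COc1cc([C@@H](O)[C@H](CO)Oc2c(OC)cc(CCCO)cc2OC)ccc1OC(CO)CO | target

## Step count and least certain steps

Total step count: 11. Longest linear sequence: 8 steps (1 → 2 → 4 → 5 → 6 → 12 → 14 → 16 → 17). The ring B branch from 7 to 17 is 7 steps.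

**Step 9 (key step, proposed new method).**
- What may go wrong: the shift may be slow at the electron-rich enol-ether terminus, so that warming brings in the [1,2]-shift and ring lithiation. Exo/endo discrimination of the aryl group may be poor, which erodes C7 (E-configured substrates are the less selective series when the anion-stabilising group is an arene). The new alkene may form with incomplete E selectivity, which would erode C8.
- Fallback (known chemistry): it sets out from 7 and 2 and comes back to the route at 17.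
  - Exhaustive silylation of 7 (TBSCl, imidazole) gives the bis-silyl ether F1. Selective methanolysis of its aryl silyl ether (K2CO3, MeOH) gives 4-[3-(TBSO)propyl]-2,6-dimethoxyphenol F2.
  - Commercial methyl (R)-2,3-dihydroxypropanoate F3 is silylated at its primary hydroxyl to methyl (R)-3-(TBSO)-2-hydroxypropanoate F4.
  - Mitsunobu coupling of F2 with F4 (PPh3, DIAD) inverts the carbinol centre and gives the (S)-aryloxy ester F5. DIBAL-H at −78 °C gives the (S)-aldehyde F6.
  - Separately, 4-bromo-2-methoxyphenol F7 is coupled with 2 under Mitsunobu conditions to aryl bromide F8. Bromine–lithium exchange with n-BuLi gives aryllithium F9.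
  - Addition of F9 to F6 in THF at −78 °C under non-chelating conditions follows the polar Felkin–Anh model (aryloxy group antiperiplanar to the incoming aryl). It should give the anti adduct F10 with the (1R,2S) configuration.
  - n-Bu4NF then removes all four silyl groups to give 17.

**Step 7.**
- What may go wrong: the vinylogous-ester carbonyl is weakly electrophilic, so reduction may be slow and poorly enantioselective, with competing conjugate reduction. The product may ionise on any acidic contact and transpose to an enal.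
- Fallback: it sets out from 10 and comes back at 11.
  - Luche reduction of 10 (NaBH4, CeCl3·7H2O, MeOH, −40 °C) gives the racemic alcohol F11.
  - Kinetic resolution by transesterification with vinyl acetate over immobilised Candida antarctica lipase B should acylate the (R)-enantiomer, as is usual for methyl carbinols with a large second substituent. This gives the (R)-acetate F12, separable from unreacted (S)-alcohol.
  - Methanolysis of F12 (K2CO3, MeOH) gives 11. The (S)-alcohol can be returned to 10 by MnO2 oxidation.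

**Step 8.**
- What may go wrong: decomposition of the sensitive γ-aryloxy allylic alkoxide during a slow alkylation, or self-condensation of the electron-rich benzyl chloride before it is intercepted.
- Fallback: it sets out from 6 and comes back at 12. The benzylic ether is made on a robust alcohol and the enol ether is built afterwards.
  - Williamson etherification of commercial (R)-but-3-yn-2-ol F13 with 6 (NaH, n-Bu4NI) gives the propargylic ether F14.
  - Hydrozirconation with Cp2Zr(H)Cl followed by I2 gives the (E)-vinyl iodide F15.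
  - Coupling of F15 with phenol F2 (made from 7 via F1 as above) using CuI, N,N-dimethylglycine and Cs2CO3 in dioxane at 90 °C, with retention of alkene geometry, gives 12. This also bypasses steps 5 to 7.

**Step 10.**
- What may go wrong: epimerisation at C8 or retro-aldol cleavage while the β-hydroxy-α-aryloxy aldehyde is exposed, or oxidative attack on the electron-rich rings during a slow cleavage.
- Fallback: it sets out from 14 and comes back at 17.
  - The C7 hydroxyl is silylated first (TBSOTf, 2,6-lutidine, −78 °C) to the tetra-silyl ether F16. This closes the retro-aldol channel.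
  - Ozonolysis at −78 °C in CH2Cl2/MeOH with direct NaBH4 quench, so the aldehyde is reduced in the cold, gives the primary alcohol F17.
  - n-Bu4NF removes all four silyl groups to give 17.

## Further compounds

F1 | step 9 | tert-butyl{3-[4-(TBSO)-3,5-dimethoxyphenyl]propoxy}dimethylsilane (bis-silyl ether of 7) | COc1cc(CCCO[Si](C)(C)C(C)(C)C)cc(OC)c1O[Si](C)(C)C(C)(C)C
F2 | step 9 | 4-[3-(TBSO)propyl]-2,6-dimethoxyphenol | COc1cc(CCCO[Si](C)(C)C(C)(C)C)cc(OC)c1O
F3 | step 9 | methyl (R)-2,3-dihydroxypropanoate | COC(=O)[C@H](O)CO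
F4 | step 9 | methyl (R)-3-(TBSO)-2-hydroxypropanoate | COC(=O)[C@H](O)CO[Si](C)(C)C(C)(C)C
F5 | step 9 | methyl (S)-3-(TBSO)-2-{4-[3-(TBSO)propyl]-2,6-dimethoxyphenoxy}propanoate | COC(=O)[C@@H](Oc1c(OC)cc(CCCO[Si](C)(C)C(C)(C)C)cc1OC)CO[Si](C)(C)C(C)(C)C
F6 | step 9 | (S)-3-(TBSO)-2-{4-[3-(TBSO)propyl]-2,6-dimethoxyphenoxy}propanal | O=C[C@@H](Oc1c(OC)cc(CCCO[Si](C)(C)C(C)(C)C)cc1OC)CO[Si](C)(C)C(C)(C)C
F7 | step 9 | 4-bromo-2-methoxyphenol | COc1cc(Br)ccc1O
F8 | step 9 | 4-bromo-1-{[1,3-bis(TBSO)propan-2-yl]oxy}-2-methoxybenzene | COc1cc(Br)ccc1OC(CO[Si](C)(C)C(C)(C)C)CO[Si](C)(C)C(C)(C)C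
F9 | step 9 | (4-{[1,3-bis(TBSO)propan-2-yl]oxy}-3-methoxyphenyl)lithium | [Li]c1ccc(OC(CO[Si](C)(C)C(C)(C)C)CO[Si](C)(C)C(C)(C)C)c(OC)c1
F10 | step 9 | (1R,2S)-1-(4-{[1,3-bis(TBSO)propan-2-yl]oxy}-3-methoxyphenyl)-3-(TBSO)-2-{4-[3-(TBSO)propyl]-2,6-dimethoxyphenoxy}propan-1-ol | COc1cc([C@@H](O)[C@H](CO[Si](C)(C)C(C)(C)C)Oc2c(OC)cc(CCCO[Si](C)(C)C(C)(C)C)cc2OC)ccc1OC(CO[Si](C)(C)C(C)(C)C)CO[Si](C)(C)C(C)(C)C
F11 | step 7 | racemic (E)-4-{4-[3-(TBSO)propyl]-2,6-dimethoxyphenoxy}but-3-en-2-ol | CC(O)/C=C/Oc1c(OC)cc(CCCO[Si](C)(C)C(C)(C)C)cc1OC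
F12 | step 7 | (2R,3E)-4-{4-[3-(TBSO)propyl]-2,6-dimethoxyphenoxy}but-3-en-2-yl acetate | C[C@@H](OC(C)=O)/C=C/Oc1c(OC)cc(CCCO[Si](C)(C)C(C)(C)C)cc1OC
F13 | step 8 | (R)-but-3-yn-2-ol | C[C@@H](O)C#C
F14 | step 8 | (R)-3-[(4-{[1,3-bis(TBSO)propan-2-yl]oxy}-3-methoxybenzyl)oxy]but-1-yne | C[C@@H](OCc1ccc(OC(CO[Si](C)(C)C(C)(C)C)CO[Si](C)(C)C(C)(C)C)c(OC)c1)C#C
F15 | step 8 | (1E,3R)-3-[(4-{[1,3-bis(TBSO)propan-2-yl]oxy}-3-methoxybenzyl)oxy]-1-iodobut-1-ene | C[C@@H](OCc1ccc(OC(CO[Si](C)(C)C(C)(C)C)CO[Si](C)(C)C(C)(C)C)c(OC)c1)/C=C/I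
F16 | step 10 | C7 O-TBS ether of 14: (1R,2S,3E)-1-(TBSO)-1-(4-{[1,3-bis(TBSO)propan-2-yl]oxy}-3-methoxyphenyl)-2-{4-[3-(TBSO)propyl]-2,6-dimethoxyphenoxy}pent-3-ene | COc1cc([C@@H](O[Si](C)(C)C(C)(C)C)[C@H](/C=C/C)Oc2c(OC)cc(CCCO[Si](C)(C)C(C)(C)C)cc2OC)ccc1OC(CO[Si](C)(C)C(C)(C)C)CO[Si](C)(C)C(C)(C)C
F17 | step 10 | (2S,3R)-3-(TBSO)-3-(4-{[1,3-bis(TBSO)propan-2-yl]oxy}-3-methoxyphenyl)-2-{4-[3-(TBSO)propyl]-2,6-dimethoxyphenoxy}propan-1-ol | COc1cc([C@@H](O[Si](C)(C)C(C)(C)C)[C@H](CO)Oc2c(OC)cc(CCCO[Si](C)(C)C(C)(C)C)cc2OC)ccc1OC(CO[Si](C)(C)C(C)(C)C)CO[Si](C)(C)C(C)(C)C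
A1 | alternative 1 | (R)-4-benzyl-3-(2-{4-[3-(TBSO)propyl]-2,6-dimethoxyphenoxy}acetyl)oxazolidin-2-one | O=C(COc1c(OC)cc(CCCO[Si](C)(C)C(C)(C)C)cc1OC)N1[C@H](Cc2ccccc2)COC1=O
A2 | alternative 1 | (R)-4-benzyl-3-[(2R,3S)-3-(4-{[1,3-bis(TBSO)propan-2-yl]oxy}-3-methoxyphenyl)-3-hydroxy-2-{4-[3-(TBSO)propyl]-2,6-dimethoxyphenoxy}propanoyl]oxazolidin-2-one (syn adduct) | COc1cc([C@H](O)[C@H](C(=O)N2[C@H](Cc3ccccc3)COC2=O)Oc2c(OC)cc(CCCO[Si](C)(C)C(C)(C)C)cc2OC)ccc1OC(CO[Si](C)(C)C(C)(C)C)CO[Si](C)(C)C(C)(C)C
A3 | alternative 2 | ethyl (E)-3-(4-{[1,3-bis(TBSO)propan-2-yl]oxy}-3-methoxyphenyl)acrylate | CCOC(=O)/C=C/c1ccc(OC(CO[Si](C)(C)C(C)(C)C)CO[Si](C)(C)C(C)(C)C)c(OC)c1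
A4 | alternative 2 | ethyl (2S,3R)-3-(4-{[1,3-bis(TBSO)propan-2-yl]oxy}-3-methoxyphenyl)-2,3-dihydroxypropanoate | COc1cc([C@@H](O)[C@@H](C(=O)OCC)O)ccc1OC(CO[Si](C)(C)C(C)(C)C)CO[Si](C)(C)C(C)(C)C
A5 | alternative 2 | ethyl (2S,3R)-3-(4-{[1,3-bis(TBSO)propan-2-yl]oxy}-3-methoxyphenyl)-3-hydroxy-2-[(4-nitrophenyl)sulfonyloxy]propanoate | COc1cc([C@@H](O)[C@@H](C(=O)OCC)OS(=O)(=O)c2ccc(cc2)[N+](=O)[O-])ccc1OC(CO[Si](C)(C)C(C)(C)C)CO[Si](C)(C)C(C)(C)C
A6 | alternative 3 | ethyl 3-(4-{[1,3-bis(TBSO)propan-2-yl]oxy}-3-methoxyphenyl)-3-oxo-2-{4-[3-(TBSO)propyl]-2,6-dimethoxyphenoxy}propanoate (racemic) | CCOC(=O)C(Oc1c(OC)cc(CCCO[Si](C)(C)C(C)(C)C)cc1OC)C(=O)c1ccc(OC(CO[Si](C)(C)C(C)(C)C)CO[Si](C)(C)C(C)(C)C)c(OC)c1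
A7 | alternative 3 | ethyl (2R,3S)-3-(4-{[1,3-bis(TBSO)propan-2-yl]oxy}-3-methoxyphenyl)-3-hydroxy-2-{4-[3-(TBSO)propyl]-2,6-dimethoxyphenoxy}propanoate (syn) | COc1cc([C@H](O)[C@H](C(=O)OCC)Oc2c(OC)cc(CCCO[Si](C)(C)C(C)(C)C)cc2OC)ccc1OC(CO[Si](C)(C)C(C)(C)C)CO[Si](C)(C)C(C)(C)C
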